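**Strategy.** The route rests on opening the ten-membered carbocycle between the two acyloxy-bearing carbons C8 and C9 (germacranolide numbering). The feature exploited is the C8,C9-diol flanked by the C1=C10 enoate: read backwards, it is a cross-pinacol of a C8 aldehyde with a 2-formyl-enoate. In one operation, chromium dichloride and Et3SiCl turn the acyclic dialdehyde into a γ-siloxyallylchromium that closes the ring through C9, sets C8 and C9, regenerates C1=C10 as the ring-cis enoate and leaves O8 free and O9 silylated for stepwise acylation. The precursor is a trans-disubstituted butyrolactone (C6, C7 from a chiral butenolide) carrying both aldehydes; the methylene lactone stays masked as its dimethylamine adduct.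

Key step: step 13

Remark: atoms are numbered as in germacranolides (ring C1–C10, lactone O6–C12(=O)–C11(C13)–C7, ester carbon C14 on C10, hydroxymethyl carbon C15 on C4), α/β follow the usual drawing with H7 α, and both ring double bonds are cis within the ring although their CIP descriptors are E.

**Step 1**
Reactants: 1 (S)-5-(hydroxymethyl)furan-2(5H)-one
Product: 2 (S)-5-[(triethylsilyloxy)methyl]furan-2(5H)-one
Conditions: Et3SiCl, imidazole, CH2Cl2, 0 °C
Reagents that add atoms: chlorotriethylsilane, CC[Si](Cl)(CC)CC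
Why: Standard silylation of the primary alcohol under weakly basic conditions that leave the C6 stereocentre of the butenolide untouched.

**Step 2**
Reactants: 2 (S)-5-[(triethylsilyloxy)methyl]furan-2(5H)-one
Product: 3 (4S,5S)-4-(1,3-dioxolan-2-yl)-5-[(triethylsilyloxy)methyl]oxolan-2-one (4,5-trans)
Conditions: benzophenone (0.1 equiv), 1,3-dioxolane (solvent), hν (medium-pressure Hg lamp, Pyrex), 10 °C, degassed
Reagents that add atoms: 1,3-dioxolane, C1COCO1
Why: Photosensitised radical conjugate addition, in which the nucleophilic 1,3-dioxolan-2-yl radical should add to the β-carbon (C7) anti to the C6 substituent, setting C7 trans to C6 and bringing in C8 as a masked aldehyde.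

**Step 3**
Reactants: 3 (4S,5S)-4-(1,3-dioxolan-2-yl)-5-[(triethylsilyloxy)methyl]oxolan-2-one
Product: 5 (3R,4S,5S)-3-[(dimethylamino)methyl]-4-(1,3-dioxolan-2-yl)-5-[(triethylsilyloxy)methyl]oxolan-2-one, via lactone lithium enolate 4 (not isolated)
Conditions: LiN(i-Pr)2, THF, −78 °C; then CH2=NMe2+ I−, −78 → 23 °C
Reagents that add atoms: N,N-dimethylmethyleneiminium iodide (Eschenmoser's salt), C=[N+](C)C.[I-]
Why: Mannich reaction of the lactone enolate, which should be aminomethylated anti to the C7 substituent; it installs C13 as the amine-masked form of the α-methylene group (the C11 centre is removed in step 18).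

**Step 4**
Reactants: 5 (3R,4S,5S)-3-[(dimethylamino)methyl]-4-(1,3-dioxolan-2-yl)-5-[(triethylsilyloxy)methyl]oxolan-2-one
Product: 6 (2S,3S,4R)-4-[(dimethylamino)methyl]-3-(1,3-dioxolan-2-yl)-5-oxooxolane-2-carbaldehyde
Conditions: (COCl)2, DMSO, CH2Cl2, −78 → −30 °C; Et3N, −78 → 0 °C
Reagents that add atoms: none
Why: Swern oxidation applied directly to the primary triethylsilyl ether (known one-pot silyl cleavage and oxidation), giving the C5 aldehyde under conditions that should not epimerise C6.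

**Step 5**
Reactants: 7 5-bromopent-1-ene
Product: 8 (pent-4-en-1-yl)triphenylphosphonium bromide
Conditions: PPh3, MeCN, reflux
Reagents that add atoms: triphenylphosphine, c1ccc(cc1)P(c1ccccc1)c1ccccc1
Why: SN2 quaternisation of a primary bromide by the phosphine.

**Step 6**
Reactants: 8 (pent-4-en-1-yl)triphenylphosphonium bromide
Product: 10 2-(triphenylphosphoranylidene)hex-5-enal, via pent-4-enylidene(triphenyl)phosphorane 9 (not isolated)
Conditions: KOt-Bu (2.1 equiv), THF, 0 °C; then HCO2Et, 0 → 23 °C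
Reagents that add atoms: ethyl formate, CCOC=O
Why: C-formylation of the non-stabilised ylide with the formate ester, the second equivalent of base converting the acylphosphonium salt into the stabilised α-alkyl formyl ylide (C15, C4–C1 and a sacrificial terminal CH2).

**Step 7**
Reactants: 6 (2S,3S,4R)-4-[(dimethylamino)methyl]-3-(1,3-dioxolan-2-yl)-5-oxooxolane-2-carbaldehyde; 10 2-(triphenylphosphoranylidene)hex-5-enal
Product: 11 (E)-2-(but-3-en-1-yl)-3-[(2R,3S,4R)-4-[(dimethylamino)methyl]-3-(1,3-dioxolan-2-yl)-5-oxooxolan-2-yl]prop-2-enal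
Conditions: toluene, 60 °C
Reagents that add atoms: none
Why: Wittig olefination with a stabilised formyl ylide, which should give the (E)-enal (formyl group trans to C6), so that C3 lies cis to C6 across C4=C5 as the ring requires.

**Step 8**
Reactants: 11 (E)-2-(but-3-en-1-yl)-3-[(2R,3S,4R)-4-[(dimethylamino)methyl]-3-(1,3-dioxolan-2-yl)-5-oxooxolan-2-yl]prop-2-enal
Product: 12 (3R,4S,5R)-3-[(dimethylamino)methyl]-4-(1,3-dioxolan-2-yl)-5-[(E)-2-(hydroxymethyl)hexa-1,5-dien-1-yl]oxolan-2-one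
Conditions: NaBH4, CeCl3·7H2O, MeOH, −40 °C
Reagents that add atoms: none
Why: Luche 1,2-reduction, selective for the enal over the lactone, delivers the C15 allylic alcohol.

**Step 9**
Reactants: 12 (3R,4S,5R)-3-[(dimethylamino)methyl]-4-(1,3-dioxolan-2-yl)-5-[(E)-2-(hydroxymethyl)hexa-1,5-dien-1-yl]oxolan-2-one
Product: 13 (3R,4S,5R)-5-[(E)-2-[(tert-butyldiphenylsilyloxy)methyl]hexa-1,5-dien-1-yl]-3-[(dimethylamino)methyl]-4-(1,3-dioxolan-2-yl)oxolan-2-one
Conditions: t-BuPh2SiCl, imidazole, CH2Cl2, 23 °C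
Reagents that add atoms: tert-butyl(chloro)diphenylsilane, CC(C)(C)[Si](Cl)(c1ccccc1)c1ccccc1
Why: Silylation of the primary allylic alcohol with a group that should outlast the acid of step 12 and the selective desilylation of step 15.

**Step 10**
Reactants: 13 (3R,4S,5R)-5-[(E)-2-[(tert-butyldiphenylsilyloxy)methyl]hexa-1,5-dien-1-yl]-3-[(dimethylamino)methyl]-4-(1,3-dioxolan-2-yl)oxolan-2-one; 14 methyl 2-(hydroxymethyl)acrylate
Product: 15 methyl (2E,6E)-6-[(tert-butyldiphenylsilyloxy)methyl]-7-[(2R,3S,4R)-4-[(dimethylamino)methyl]-3-(1,3-dioxolan-2-yl)-5-oxooxolan-2-yl]-2-(hydroxymethyl)hepta-2,6-dienoate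
Conditions: second-generation Hoveyda–Grubbs catalyst RuCl2(H2IMes)(=CH-C6H4-2-O-i-Pr) (10 mol %), camphorsulfonic acid (1.1 equiv), 14 (10 equiv), CH2Cl2, 40 °C; NaHCO3 wash
Reagents that add atoms: none
Why: Olefin cross-metathesis of the monosubstituted alkene with a 1,1-disubstituted acrylate attaches C10, C14 and C9 in one step; the amine is protected as its salt, the trisubstituted C4=C5 is inert, and the C1=C10 geometry is immaterial because step 13 resets it.

**Step 11**
Reactants: 15 methyl (2E,6E)-6-[(tert-butyldiphenylsilyloxy)methyl]-7-[(2R,3S,4R)-4-[(dimethylamino)methyl]-3-(1,3-dioxolan-2-yl)-5-oxooxolan-2-yl]-2-(hydroxymethyl)hepta-2,6-dienoate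
Product: 16 methyl (2E,6E)-6-[(tert-butyldiphenylsilyloxy)methyl]-7-[(2R,3S,4R)-4-[(dimethylamino)methyl]-3-(1,3-dioxolan-2-yl)-5-oxooxolan-2-yl]-2-formylhepta-2,6-dienoate
Conditions: activated MnO2, CH2Cl2, 23 °C
Reagents that add atoms: none
Why: Chemoselective oxidation of the only free (allylic) alcohol to the C9 aldehyde, tolerated by the tertiary amine and the acetal.

**Step 12**
Reactants: 16 methyl (2E,6E)-6-[(tert-butyldiphenylsilyloxy)methyl]-7-[(2R,3S,4R)-4-[(dimethylamino)methyl]-3-(1,3-dioxolan-2-yl)-5-oxooxolan-2-yl]-2-formylhepta-2,6-dienoate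
Product: 17 methyl (2E,6E)-6-[(tert-butyldiphenylsilyloxy)methyl]-7-[(2R,3S,4R)-4-[(dimethylamino)methyl]-3-formyl-5-oxooxolan-2-yl]-2-formylhepta-2,6-dienoate
Conditions: 2 M aq. HCl–THF (1:4), 23 °C; NaHCO3 work-up; used at once
Reagents that add atoms: water, O
Why: Acid hydrolysis of the dioxolane frees the C8 aldehyde, while the tert-butyldiphenylsilyl ether and the protonated amine should survive and the all-trans lactone protects C7 against epimerisation.

**Step 13**
Reactants: 17 methyl (2E,6E)-6-[(tert-butyldiphenylsilyloxy)methyl]-7-[(2R,3S,4R)-4-[(dimethylamino)methyl]-3-formyl-5-oxooxolan-2-yl]-2-formylhepta-2,6-dienoate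
Product: 19 methyl 15-(tert-butyldiphenylsilyloxy)-13-(dimethylamino)-8β-hydroxy-9α-(triethylsilyloxy)-11βH-11,13-dihydrogermacra-1(10)E,4E-dien-6α,12-olid-14-oate, via γ-siloxyallylchromium dichloride 18 (not isolated)
Conditions: CrCl2 (8 equiv), Et3SiCl (1.5 equiv), DMF–THF, 0 → 23 °C, syringe-pump addition of 17 (final 2 mM); aq. NaHCO3 work-up
Reagents that add atoms: chlorotriethylsilane, CC[Si](Cl)(CC)CC
Why: Proposed new method: divalent chromium, helped by O-silylation with Et3SiCl, should reduce only the doubly activated 2-formyl-enoate of 17 by two electrons to the γ-siloxyallylchromium 18 (chromium on C1, push–pull β-siloxyacrylate across C9=C10), which adds through C9 to the C8 aldehyde in a six-membered Zimmerman–Traxler chair (SE2′) and thereby re-forms C1=C10; the closest known reactions are the intermolecular CrCl2/R3SiCl cross-pinacol-type coupling of enones and enals with aldehydes and Nozaki–Hiyama–Kishi allylchromium macrocyclisations to ten-membered rings. The ten-membered carbocycle closes in a 10-exo-trig mode at the aldehyde with the whole allyl unit inside the new ring. The C1=C10 geometry is set anew: A1,2 strain with the C10 ester and the short C2–C7 tether both force C2 pseudoaxial on C1, which gives the ring-cis enoate (ester trans to C2) whatever the geometry of 17. C9 is controlled by the enol geometry (siloxy group trans to the ester, the preferred β-alkoxyacrylate arrangement, hence axial in the chair), which leads to the threo, ring-trans C8/C9 relationship; C8 is controlled by the C7 stereocentre of the trans-lactone, C9 arriving anti to the C7–C11 bond past H7 with the carbonyl oxygen on the C6 side (Felkin–Anh), which places O8 cis to C11. The step needs chemoselective reduction of the enal over the saturated aldehyde and the lactone (only the conjugated, silyl-activated carbonyl is reducible by CrCl2), attack through C9 and not C1 (chromium stays on the carbon remote from oxygen, as in the intermolecular precedent) and ring closure over oligomerisation (slow addition at high dilution); a limited amount of Et3SiCl should leave the chromium alkoxide on O8 unsilylated.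

**Step 14**
Reactants: 19 methyl 15-(tert-butyldiphenylsilyloxy)-13-(dimethylamino)-8β-hydroxy-9α-(triethylsilyloxy)-11βH-11,13-dihydrogermacra-1(10)E,4E-dien-6α,12-olid-14-oate
Product: 20 methyl 15-(tert-butyldiphenylsilyloxy)-13-(dimethylamino)-8β-(2-methylpropanoyloxy)-9α-(triethylsilyloxy)-11βH-11,13-dihydrogermacra-1(10)E,4E-dien-6α,12-olid-14-oate
Conditions: (i-PrCO)2O, DMAP, Et3N, CH2Cl2, 0 → 23 °C
Reagents that add atoms: isobutyric anhydride, CC(C)C(=O)OC(=O)C(C)C
Why: DMAP-catalysed acylation of the only free hydroxyl (O8) under conditions too weakly basic for silyl migration or lactone translocation.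

**Step 15**
Reactants: 20 methyl 15-(tert-butyldiphenylsilyloxy)-13-(dimethylamino)-8β-(2-methylpropanoyloxy)-9α-(triethylsilyloxy)-11βH-11,13-dihydrogermacra-1(10)E,4E-dien-6α,12-olid-14-oate
Product: 21 methyl 15-(tert-butyldiphenylsilyloxy)-13-(dimethylamino)-9α-hydroxy-8β-(2-methylpropanoyloxy)-11βH-11,13-dihydrogermacra-1(10)E,4E-dien-6α,12-olid-14-oate
Conditions: HF·pyridine, pyridine, THF, 0 °C
Reagents that add atoms: none
Why: Buffered fluoride cleaves the secondary triethylsilyl ether far faster than the primary tert-butyldiphenylsilyl ether and should not trigger acyl migration.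

**Step 16**
Reactants: 21 methyl 15-(tert-butyldiphenylsilyloxy)-13-(dimethylamino)-9α-hydroxy-8β-(2-methylpropanoyloxy)-11βH-11,13-dihydrogermacra-1(10)E,4E-dien-6α,12-olid-14-oate
Product: 22 methyl 9α-acetoxy-15-(tert-butyldiphenylsilyloxy)-13-(dimethylamino)-8β-(2-methylpropanoyloxy)-11βH-11,13-dihydrogermacra-1(10)E,4E-dien-6α,12-olid-14-oate
Conditions: Ac2O, pyridine, DMAP (cat.), CH2Cl2, 0 °C
Reagents that add atoms: acetic anhydride, CC(=O)OC(C)=O
Why: Fast DMAP-catalysed acetylation of the allylic C9 hydroxyl, which should outrun O8-to-O9 acyl migration.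

**Step 17**
Reactants: 22 methyl 9α-acetoxy-15-(tert-butyldiphenylsilyloxy)-13-(dimethylamino)-8β-(2-methylpropanoyloxy)-11βH-11,13-dihydrogermacra-1(10)E,4E-dien-6α,12-olid-14-oate
Product: 23 methyl 9α-acetoxy-13-(dimethylamino)-15-hydroxy-8β-(2-methylpropanoyloxy)-11βH-11,13-dihydrogermacra-1(10)E,4E-dien-6α,12-olid-14-oate
Conditions: HF·pyridine, THF, 23 °C
Reagents that add atoms: none
Why: Acidic fluoride removes the primary silyl ether without the basic conditions that could hydrolyse or shift the three esters.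

**Step 18**
Reactants: 23 methyl 9α-acetoxy-13-(dimethylamino)-15-hydroxy-8β-(2-methylpropanoyloxy)-11βH-11,13-dihydrogermacra-1(10)E,4E-dien-6α,12-olid-14-oate
Product: 25 methyl 9α-acetoxy-15-hydroxy-8β-(2-methylpropanoyloxy)germacra-1(10)E,4E,11(13)-trien-6α,12-olid-14-oate (CNP0242134.2), via quaternary trimethylammonium iodide 24 (not isolated)
Conditions: MeI, MeCN, 23 °C; then aq. NaHCO3, EtOAc, 23 °C
Reagents that add atoms: none
Why: N-methylation followed by mild-base E1cB elimination of trimethylamine unveils the α-methylene lactone as the last operation, which removes the C11 stereocentre and leaves the esters intact.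

**Compound list**
1 | (S)-5-(hydroxymethyl)furan-2(5H)-one | O=C1C=C[C@@H](CO)O1 | starting material
2 | (S)-5-[(triethylsilyloxy)methyl]furan-2(5H)-one | O=C1C=C[C@@H](CO[Si](CC)(CC)CC)O1 | intermediate
3 | (4S,5S)-4-(1,3-dioxolan-2-yl)-5-[(triethylsilyloxy)methyl]oxolan-2-one (4,5-trans) | O=C1C[C@H](C2OCCO2)[C@@H](CO[Si](CC)(CC)CC)O1 | intermediate
4 | lithium enolate of 3 | [Li]OC1=C[C@H](C2OCCO2)[C@@H](CO[Si](CC)(CC)CC)O1 | intermediate (not isolated)
5 | (3R,4S,5S)-3-[(dimethylamino)methyl]-4-(1,3-dioxolan-2-yl)-5-[(triethylsilyloxy)methyl]oxolan-2-one (all-trans) | CN(C)C[C@@H]1C(=O)O[C@H](CO[Si](CC)(CC)CC)[C@H]1C2OCCO2 | intermediate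
6 | (2S,3S,4R)-4-[(dimethylamino)methyl]-3-(1,3-dioxolan-2-yl)-5-oxooxolane-2-carbaldehyde | CN(C)C[C@@H]1C(=O)O[C@H](C=O)[C@H]1C2OCCO2 | intermediate
7 | 5-bromopent-1-ene | C=CCCCBr | starting material
8 | (pent-4-en-1-yl)triphenylphosphonium bromide | C=CCCC[P+](c1ccccc1)(c1ccccc1)c1ccccc1.[Br-] | intermediate
9 | pent-4-enylidene(triphenyl)phosphorane | C=CCCC=P(c1ccccc1)(c1ccccc1)c1ccccc1 | intermediate (not isolated)
10 | 2-(triphenylphosphoranylidene)hex-5-enal | C=CCCC(C=O)=P(c1ccccc1)(c1ccccc1)c1ccccc1 | intermediate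
11 | (E)-2-(but-3-en-1-yl)-3-[(2R,3S,4R)-4-[(dimethylamino)methyl]-3-(1,3-dioxolan-2-yl)-5-oxooxolan-2-yl]prop-2-enal | CN(C)C[C@@H]1C(=O)O[C@H](/C=C(/C=O)CCC=C)[C@H]1C2OCCO2 | intermediate
12 | (3R,4S,5R)-3-[(dimethylamino)methyl]-4-(1,3-dioxolan-2-yl)-5-[(E)-2-(hydroxymethyl)hexa-1,5-dien-1-yl]oxolan-2-one | CN(C)C[C@@H]1C(=O)O[C@H](/C=C(/CO)CCC=C)[C@H]1C2OCCO2 | intermediate
13 | (3R,4S,5R)-5-[(E)-2-[(tert-butyldiphenylsilyloxy)methyl]hexa-1,5-dien-1-yl]-3-[(dimethylamino)methyl]-4-(1,3-dioxolan-2-yl)oxolan-2-one | CN(C)C[C@@H]1C(=O)O[C@H](/C=C(/CO[Si](c2ccccc2)(c2ccccc2)C(C)(C)C)CCC=C)[C@H]1C3OCCO3 | intermediate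
14 | methyl 2-(hydroxymethyl)acrylate | C=C(CO)C(=O)OC | starting material
15 | methyl (2E,6E)-6-[(tert-butyldiphenylsilyloxy)methyl]-7-[(2R,3S,4R)-4-[(dimethylamino)methyl]-3-(1,3-dioxolan-2-yl)-5-oxooxolan-2-yl]-2-(hydroxymethyl)hepta-2,6-dienoate | CN(C)C[C@@H]1C(=O)O[C@H](/C=C(/CO[Si](c2ccccc2)(c2ccccc2)C(C)(C)C)CC/C=C(\CO)C(=O)OC)[C@H]1C3OCCO3 | intermediate
16 | methyl (2E,6E)-6-[(tert-butyldiphenylsilyloxy)methyl]-7-[(2R,3S,4R)-4-[(dimethylamino)methyl]-3-(1,3-dioxolan-2-yl)-5-oxooxolan-2-yl]-2-formylhepta-2,6-dienoate | CN(C)C[C@@H]1C(=O)O[C@H](/C=C(/CO[Si](c2ccccc2)(c2ccccc2)C(C)(C)C)CC/C=C(\C=O)C(=O)OC)[C@H]1C3OCCO3 | intermediate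
17 | methyl (2E,6E)-6-[(tert-butyldiphenylsilyloxy)methyl]-7-[(2R,3S,4R)-4-[(dimethylamino)methyl]-3-formyl-5-oxooxolan-2-yl]-2-formylhepta-2,6-dienoate (seco-8,9-dialdehyde) | CN(C)C[C@@H]1C(=O)O[C@H](/C=C(/CO[Si](c2ccccc2)(c2ccccc2)C(C)(C)C)CC/C=C(\C=O)C(=O)OC)[C@H]1C=O | intermediate
18 | γ-(triethylsiloxy)allylchromium dichloride from 17 (Cr on C1, enol silyl ether C9=C10 with the siloxy group trans to the ester, C1 configuration undefined) | CN(C)C[C@@H]1C(=O)O[C@H](/C=C(/CO[Si](c2ccccc2)(c2ccccc2)C(C)(C)C)CCC([Cr](Cl)Cl)/C(C(=O)OC)=C\O[Si](CC)(CC)CC)[C@H]1C=O | intermediate (not isolated)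
19 | methyl 15-(tert-butyldiphenylsilyloxy)-13-(dimethylamino)-8β-hydroxy-9α-(triethylsilyloxy)-11βH-11,13-dihydrogermacra-1(10)E,4E-dien-6α,12-olid-14-oate | CN(C)C[C@@H]1C(=O)O[C@@H]2/C=C(/CO[Si](c3ccccc3)(c3ccccc3)C(C)(C)C)CC/C=C(/C(=O)OC)[C@H](O[Si](CC)(CC)CC)[C@@H](O)[C@@H]12 | intermediate
20 | methyl 15-(tert-butyldiphenylsilyloxy)-13-(dimethylamino)-8β-(2-methylpropanoyloxy)-9α-(triethylsilyloxy)-11βH-11,13-dihydrogermacra-1(10)E,4E-dien-6α,12-olid-14-oate | CN(C)C[C@@H]1C(=O)O[C@@H]2/C=C(/CO[Si](c3ccccc3)(c3ccccc3)C(C)(C)C)CC/C=C(/C(=O)OC)[C@H](O[Si](CC)(CC)CC)[C@@H](OC(=O)C(C)C)[C@@H]12 | intermediate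
21 | methyl 15-(tert-butyldiphenylsilyloxy)-13-(dimethylamino)-9α-hydroxy-8β-(2-methylpropanoyloxy)-11βH-11,13-dihydrogermacra-1(10)E,4E-dien-6α,12-olid-14-oate | CN(C)C[C@@H]1C(=O)O[C@@H]2/C=C(/CO[Si](c3ccccc3)(c3ccccc3)C(C)(C)C)CC/C=C(/C(=O)OC)[C@H](O)[C@@H](OC(=O)C(C)C)[C@@H]12 | intermediate
22 | methyl 9α-acetoxy-15-(tert-butyldiphenylsilyloxy)-13-(dimethylamino)-8β-(2-methylpropanoyloxy)-11βH-11,13-dihydrogermacra-1(10)E,4E-dien-6α,12-olid-14-oate | CN(C)C[C@@H]1C(=O)O[C@@H]2/C=C(/CO[Si](c3ccccc3)(c3ccccc3)C(C)(C)C)CC/C=C(/C(=O)OC)[C@H](OC(C)=O)[C@@H](OC(=O)C(C)C)[C@@H]12 | intermediate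
23 | methyl 9α-acetoxy-13-(dimethylamino)-15-hydroxy-8β-(2-methylpropanoyloxy)-11βH-11,13-dihydrogermacra-1(10)E,4E-dien-6α,12-olid-14-oate | CN(C)C[C@@H]1C(=O)O[C@@H]2/C=C(/CO)CC/C=C(/C(=O)OC)[C@H](OC(C)=O)[C@@H](OC(=O)C(C)C)[C@@H]12 | intermediate
24 | N-methyl quaternary ammonium iodide of 23 | C[N+](C)(C)C[C@@H]1C(=O)O[C@@H]2/C=C(/CO)CC/C=C(/C(=O)OC)[C@H](OC(C)=O)[C@@H](OC(=O)C(C)C)[C@@H]12.[I-] | intermediate (not isolated)
25 | methyl 9α-acetoxy-15-hydroxy-8β-(2-methylpropanoyloxy)germacra-1(10)E,4E,11(13)-trien-6α,12-olid-14-oate, (6R,7S,8S,9S), CNP0242134.2 | C=C1C(=O)O[C@@H]2/C=C(/CO)CC/C=C(/C(=O)OC)[C@H](OC(C)=O)[C@@H](OC(=O)C(C)C)[C@@H]12 | target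

**Step count.** Total: 18 steps. Longest linear sequence: 16 steps (steps 1–4 and 7–18).

**Steps most likely to fail**

1. Step 13. The allylchromium may form unselectively, bond through C1 to an eight-membered ring, couple between molecules, add with poor facial selectivity at C8/C9, or end up silylated on both oxygens.

2. Step 10. The amine may sequester the ruthenium catalyst, and productive metathesis with the 1,1-disubstituted acrylate may be slower than homodimerisation of 13. The fallback sets out from 13 and comes back at 17. The terminal alkene is dihydroxylated in preference to the trisubstituted alkene, which is deactivated and shielded by its two allylic oxygens (OsO4 cat., N-methylmorpholine N-oxide, acetone–water), to the 5,6-dihydroxyhexenyl lactone F1. NaIO4 cleavage gives (E)-4-[(tert-butyldiphenylsilyloxy)methyl]-5-[lactonyl]pent-4-enal F2 (C1 aldehyde). Aldol addition of the lithium enolate of methyl 3,3-dimethoxypropanoate (COC(=O)CC(OC)OC; LiN(i-Pr)2, THF, −78 °C) gives the β-hydroxy ester F3. Mesylation (MsCl, Et3N) to the mesylate F4 and elimination with DBU give methyl 2-(dimethoxymethyl)hepta-2,6-dienoate F5. Aqueous HCl–THF then cleaves both acetals at once and returns to 17.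

3. Step 7. The hindered formyl ylide may react sluggishly, with epimerisation at C6 or thermal loss of dimethylamine on prolonged heating. The fallback sets out from 6 and comes back at 11. It is an amine-catalysed cross-aldol condensation with hex-5-enal (C=CCCCC=O, added slowly; pyrrolidine, benzoic acid, CH2Cl2, 23 °C), in which 6 can only act as the acceptor. The 2-(but-3-en-1-yl)-3-hydroxy-3-[lactonyl]propanal F6 forms first and dehydrates in the flask to the thermodynamically preferred (E)-enal 11.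

**Further compounds**
F1 | step 10 | (3R,4S,5R)-5-[(E)-2-[(tert-butyldiphenylsilyloxy)methyl]-5,6-dihydroxyhex-1-en-1-yl]-3-[(dimethylamino)methyl]-4-(1,3-dioxolan-2-yl)oxolan-2-one (both carbinol epimers) | CN(C)C[C@@H]1C(=O)O[C@H](/C=C(/CO[Si](c2ccccc2)(c2ccccc2)C(C)(C)C)CCC(O)CO)[C@H]1C3OCCO3
F2 | step 10 | (E)-4-[(tert-butyldiphenylsilyloxy)methyl]-5-[(2R,3S,4R)-4-[(dimethylamino)methyl]-3-(1,3-dioxolan-2-yl)-5-oxooxolan-2-yl]pent-4-enal | CN(C)C[C@@H]1C(=O)O[C@H](/C=C(/CO[Si](c2ccccc2)(c2ccccc2)C(C)(C)C)CCC=O)[C@H]1C3OCCO3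
F3 | step 10 | methyl (E)-6-[(tert-butyldiphenylsilyloxy)methyl]-2-(dimethoxymethyl)-3-hydroxy-7-[lactonyl as in F2]hept-6-enoate (diastereomer mixture at C2/C3) | CN(C)C[C@@H]1C(=O)O[C@H](/C=C(/CO[Si](c2ccccc2)(c2ccccc2)C(C)(C)C)CCC(O)C(C(OC)OC)C(=O)OC)[C@H]1C3OCCO3
F4 | step 10 | 3-methanesulfonate of F3 | CN(C)C[C@@H]1C(=O)O[C@H](/C=C(/CO[Si](c2ccccc2)(c2ccccc2)C(C)(C)C)CCC(OS(C)(=O)=O)C(C(OC)OC)C(=O)OC)[C@H]1C3OCCO3
F5 | step 10 | methyl (6E)-6-[(tert-butyldiphenylsilyloxy)methyl]-2-(dimethoxymethyl)-7-[lactonyl as in F2]hepta-2,6-dienoate (2E/2Z mixture) | CN(C)C[C@@H]1C(=O)O[C@H](/C=C(/CO[Si](c2ccccc2)(c2ccccc2)C(C)(C)C)CCC=C(C(OC)OC)C(=O)OC)[C@H]1C3OCCO3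
F6 | step 7 | 2-(but-3-en-1-yl)-3-hydroxy-3-[4-[(dimethylamino)methyl]-3-(1,3-dioxolan-2-yl)-5-oxooxolan-2-yl]propanal (lactone stereocentres as in 6, new centres as mixture) | CN(C)C[C@@H]1C(=O)O[C@H](C(O)C(C=O)CCC=C)[C@H]1C2OCCO2
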